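The readings were generated by integration with constants of no real substance; noise was put on by code.

Each flask is read at a fixed time, so the ratio to reckon is that time over a half-life, once for substrate and once for intermediate, and you need both half-lives from the earlier runs, teal and blue.

all flasks: substrate 0.050 M
- teal: solid reagent 0.55 equiv; temperature 54 °C; run made earlier
- blue: solid reagent 2.2 equiv; temperature 63 °C; run made earlier
- delta: solid reagent 1.10 equiv; temperature 50 °C; time 15 min
- gamma: solid reagent 1.10 equiv; temperature 58 °C; time 15 min
- eta: solid reagent 1.10 equiv; temperature 66 °C; time 15 min

- teal (time / min: substrate / %, intermediate / %, target / %): 1.33: 78.9, 20.0, 0; 2.50: 64.8, 34.7, 0; 4.00: 50.7, 47.1, 0.9; 8.00: 27.1, 69.2, 5.1; 15.0: 7.0, 80.1, 13.9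
- blue (time / min: substrate / %, intermediate / %, target / %): 0.667: 74.0, 25.5, 1.6; 1.33: 55.2, 44.8, 0; 2.00: 41.1, 60.0, 1.7; 4.00: 16.6, 81.7, 3.1; 8.00: 3.4, 88.0, 10.0

(standard deviation of a reading: 1 percentage point)

- which of these there is most of at the end, counted by the substrate in it, delta (target / substrate / intermediate)
- which of these there is most of at the end, counted by the substrate in it, gamma (target / substrate / intermediate)
- which of these there is most of at the end, counted by the substrate in it, eta (target / substrate / intermediate)
- amount of the one of these that there is most of at the end, in percent of the substrate charged, delta
- amount of the one of these that there is most of at the end, in percent of the substrate charged, gamma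
- amount of the one of these that there is most of at the end, in percent of the substrate charged, eta

- the earlier runs were read with a standard deviation of 1 percentage point
- at the start none of the solid reagent is in solution
- a reading or a percentage of target counts all its forms, free or not

Start with substrate in blue, the run nearest to eta. Its first-order constant k, the logarithm of charge over what is left divided by the time, comes from the last reading as 0.423 min⁻¹, so its half-life is 1.64 min.

For intermediate, let κ be the fraction of it turned into target per minute, treated as pseudo-first-order. You can read κ in two ways. The whole-run way divides the last target by the area under the intermediate curve, giving 0.0161 min⁻¹ in teal and 0.0182 min⁻¹ in blue. The last-window way divides the target gained between the last two readings by the time and the mean intermediate, giving 0.0168 min⁻¹ in teal and 0.0203 min⁻¹ in blue.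

The two nearly agree in teal, while in blue the window reads larger than the whole run. The whole-run figure is the one to distrust. Teal still shows target at 0 % after 2.50 min with intermediate at 34.7 %, so the early minutes add area without adding target, which fits a solid reagent that starts out of solution.

I therefore carry blue's window value as h, the half-life of intermediate 34.1 min. Against the asked 15 min, that makes 0.440 of a half-life of intermediate but 9.15 half-lives of substrate, both as read in blue. My own reckoning for eta lets substrate delay intermediate by 2.36 min, then halves intermediate every h, which gives 77.3 %. Eta is warmer than blue, 66 °C against 63 °C, so I expect the true figure to lie below this.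

The forecast, holding that “Intermediate remains dominant throughout”, gave intermediate at 71 % in delta, intermediate at 81 % in gamma and intermediate at 77 % in eta.

The flask gives intermediate at 71.8 % in delta, intermediate at 79.1 % in gamma and intermediate at 68.7 % in eta.

    substrate → intermediate (k = 0.00180 s⁻¹, Ea = 100 kJ mol⁻¹)
    partner + intermediate → target (k = 0.0100 L mol⁻¹ s⁻¹, Ea = 64.0 kJ mol⁻¹)
    crystals ⇌ target, rate k3*(cs3 - [target]) while solid is left; crystals form when [target] > cs3 (solubility = 23.0 mM, k = 0.0200 s⁻¹)
    solid reagent ⇌ partner, rate k4*(cs4 - [partner]) while solid is left; crystals form when [partner] > cs4 (solubility = 28.0 mM, k = 0.00280 s⁻¹)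
    (constants at 50 °C)

Here partner is the dissolved form of the solid reagent. Eta ends 8.6 percentage points below my reckoning, and its intermediate half-life at 15.0 min is 20 min, shorter than h. Run on from the end of eta to 40 min, h gives 41.3 % and the shorter value 28.3 %, and that neighbour flask holds 26.3 %. So none of the flasks has come to rest at 15 min. At 150 min intermediate is down to 17.3 % in delta and 8.31 % in gamma, and in eta to 3.56 %, with target at 96.4 %, of which crystals hold 50.4 %.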